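The plan closes each flavan ring C last, at C4–C4a. Middle C4 is benzylic to bottom ring A (it sits on bottom C8), so a trans C3–C4 epoxide opens there when the free ortho carbon of the ring A aryl ether on O1 attacks. This single 6-endo Friedel–Crafts step forms C4–C4a, closes middle ring C and fixes C4 anti to the C3 oxygen (2,4-cis); C3 is inverted afterwards through the ketone. The precursor is an erythro aryl ether of a trans-epoxy alcohol built from the bottom flavan 8-carbaldehyde by Claisen–Schmidt condensation, CBS reduction, Shi epoxidation and Mitsunobu etherification. The same sequence, in the mirror-image series, adds the top unit.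

Key step: step 14

Conventions: flavan numbering is used in each unit (O1, C2, C3, C4, C4a, C5–C8, C8a; ring A = benzo ring, ring B = 2-aryl ring, ring C = pyran ring); Bn = benzyl. "Bot" = (2S,3S,4R)-3,4,5,7-tetrakis(benzyloxy)-2-[4-(benzyloxy)phenyl]-6-bromochroman-8-yl (2,3-cis, 3,4-trans). "Dim" = (2R,3R)-3,5,7-tris(benzyloxy)-2-[4-(benzyloxy)phenyl]-6-bromo-4-(Bot)chroman-8-yl with 2-aryl, 3-OBn and 4-Bot all cis.

Assumption: in the oxazaborolidine reductions the aryl group is taken as the larger ketone substituent, so the (S)-catalyst gives the (R)-allylic alcohol; should the sense be the reverse, the two catalyst enantiomers are exchanged.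

**Bottom unit**

Step 1
Reactants: 1 4-(benzyloxy)benzaldehyde
Product: 2 rac-1-[4-(benzyloxy)phenyl]prop-2-en-1-ol
Conditions: CH2=CHMgBr, THF, 0 °C; aq. NH4Cl
Reagents that add atoms: vinylmagnesium bromide, C=C[Mg]Br
Why: Grignard 1,2-addition to the aldehyde gives the secondary allylic alcohol that the kinetic resolution of step 2 needs.

Step 2
Reactants: 2 rac-1-[4-(benzyloxy)phenyl]prop-2-en-1-ol
Product: 3 (R)-[4-(benzyloxy)phenyl][(S)-oxiran-2-yl]methanol (erythro)
Conditions: Ti(OiPr)4, D-(−)-diisopropyl tartrate, t-BuOOH (0.6 equiv), 4 Å molecular sieves, CH2Cl2, −20 °C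
Reagents that add atoms: tert-butyl hydroperoxide, CC(C)(C)OO
Why: Sharpless kinetic resolution: the titanium tartrate complex should epoxidise the (S)-enantiomer of 2 much faster than the (R)-enantiomer and on the face that gives the erythro epoxy alcohol, so both stereocentres of 3 are set by the catalyst and unreacted (R)-2 is separated.

Step 3
Reactants: 4 3,5-bis(benzyloxy)phenol
Product: 5 3,5-bis(benzyloxy)-2-iodophenol
Conditions: I2, NaHCO3, THF/H2O, 0 °C
Reagents that add atoms: iodine, [I][I]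
Why: Electrophilic aromatic iodination of the phenoxide should go to the less hindered position beside the hydroxyl and not to the position between the two benzyloxy groups; the iodine blocks one ortho carbon and is the later formyl handle at C8.

Step 4
Reactants: 3 (R)-[4-(benzyloxy)phenyl][(S)-oxiran-2-yl]methanol, 5 3,5-bis(benzyloxy)-2-iodophenol
Product: 6 (S)-2-{(S)-[4-(benzyloxy)phenyl][3,5-bis(benzyloxy)-2-iodophenoxy]methyl}oxirane (threo)
Conditions: PPh3, diisopropyl azodicarboxylate, toluene, 0 °C → rt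
Reagents that add atoms: none
Why: Mitsunobu etherification displaces the activated benzylic hydroxyl by the phenoxide with inversion, turning the erythro alcohol into the threo aryl ether, while the adjacent epoxide is a spectator whose inductive effect disfavours ionisation at the carbinol carbon.

Step 5
Reactants: 6 threo epoxy aryl ether
Product: 7 (2S,3S)-5,7-bis(benzyloxy)-2-[4-(benzyloxy)phenyl]-8-iodochroman-3-ol (2,3-cis)
Conditions: AuCl3 (5 mol%), AgOSO2CF3 (15 mol%), ClCH2CH2Cl, rt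
Reagents that add atoms: none
Why: Lewis-acid-promoted 6-endo epoxy–arene (Friedel–Crafts) cyclisation: the only free ortho carbon of ring A opens the epoxide at its terminal CH2, leaving C2 and C3 untouched, so the threo ether gives the 2,3-cis flavan-3-ol, while attack at the internal carbon (5-exo) is disfavoured by hindrance and by the adjacent C–O bond.

Step 6
Reactants: 7 8-iodo flavan-3-ol
Product: 8 (2S,3S,4R)-5,7-bis(benzyloxy)-2-[4-(benzyloxy)phenyl]-8-iodochromane-3,4-diol (2,3-cis, 3,4-trans)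
Conditions: 2,3-dichloro-5,6-dicyano-1,4-benzoquinone (DDQ), CH2Cl2/H2O, rt
Reagents that add atoms: water, O
Why: DDQ abstracts hydride from C4, which is benzylic to the trioxygenated ring A, and water adds to the cation anti to the axial 3-hydroxyl, giving the 3,4-trans diol (benzylic C4 oxidation of flavans in the presence of an oxygen nucleophile); doing this on the monomer avoids the doubly benzylic C4–H bonds that the dimer and trimer contain.

Step 7
Reactants: 8 flavan-3,4-diol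
Product: 9 (2S,3S,4R)-3,4,5,7-tetrakis(benzyloxy)-2-[4-(benzyloxy)phenyl]-8-iodochromane
Conditions: NaH, BnBr, Bu4NI (cat.), DMF, 0 °C → rt
Reagents that add atoms: benzyl bromide, BrCc1ccccc1
Why: Williamson etherification of both secondary alkoxides gives benzyl ethers that are removed with all the others in the last step.

Step 8
Reactants: 9 8-iodo pentabenzyl ether
Product: 11 (2S,3S,4R)-3,4,5,7-tetrakis(benzyloxy)-2-[4-(benzyloxy)phenyl]chromane-8-carbaldehyde, via aryllithium 10 (not isolated)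
Conditions: n-BuLi, THF, −78 °C; then DMF, −78 → 0 °C; aq. NH4Cl
Reagents that add atoms: N,N-dimethylformamide, CN(C)C=O
Why: Iodine–lithium exchange is fast at −78 °C and formylation of the aryllithium with DMF puts the aldehyde at C8 without any regiochemical question, because the iodine was placed there in step 3.

Step 9
Reactants: 11 bottom 8-carbaldehyde
Product: 12 (2S,3S,4R)-3,4,5,7-tetrakis(benzyloxy)-2-[4-(benzyloxy)phenyl]-6-bromochromane-8-carbaldehyde (Bot–CHO)
Conditions: N-bromosuccinimide, CH2Cl2/MeCN, 0 °C, dark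
Reagents that add atoms: N-bromosuccinimide, BrN1C(=O)CCC1=O
Why: Electrophilic bromination at C6, the only free ring A position; the bromine blocks this nucleophilic site and should force the 5- and 7-benzyloxy groups out of the ring plane, which lowers the donor strength of ring A so that the later C8-benzylic epoxide and the C4 benzyl ether do not ionise freely, and it leaves with the benzyl groups at the end.

**Middle unit**

Step 10
Reactants: 12 Bot–CHO, 13 4'-(benzyloxy)acetophenone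
Product: 14 (E)-1-[4-(benzyloxy)phenyl]-3-(Bot)prop-2-en-1-one
Conditions: KOH, EtOH/THF, rt
Reagents that add atoms: none
Why: Claisen–Schmidt condensation of the non-enolisable aldehyde with the methyl ketone gives the (E)-enone after dehydration.

Step 11
Reactants: 14 chalcone
Product: 15 (R,E)-1-[4-(benzyloxy)phenyl]-3-(Bot)prop-2-en-1-ol
Conditions: (S)-1-methyl-3,3-diphenyltetrahydro-1H,3H-pyrrolo[1,2-c][1,3,2]oxazaborole ((S)-Me-CBS), BH3·SMe2, THF, −30 °C; MeOH
Reagents that add atoms: none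
Why: CBS reduction: the oxazaborolidine–borane complex binds the carbonyl oxygen anti to the aryl group and delivers hydride to one face, setting the carbinol centre as (R), and 1,2-reduction is expected because the electron-rich β-aryl group makes the enone a poor conjugate acceptor.

Step 12
Reactants: 15 (R)-allylic alcohol
Product: 16 (1S,2R,3R)-1-[4-(benzyloxy)phenyl]-2,3-epoxy-3-(Bot)propan-1-ol (threo alcohol, trans-epoxide)
Conditions: 1,2:4,5-di-O-isopropylidene-β-D-erythro-2,3-hexodiulo-2,6-pyranose (D-fructose-derived Shi ketone), Oxone (2KHSO5·KHSO4·K2SO4), K2CO3, Bu4NHSO4, MeCN/CH2(OMe)2/aq. Na2B4O7 buffer, 0 °C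
Reagents that add atoms: potassium peroxymonosulfate, [K+].[O-]S(=O)(=O)OO
Why: Shi epoxidation: the chiral dioxirane transfers oxygen to the trans alkene through a spiro transition state on the face that this ketone also uses for trans-β-methylstyrene ((R,R)-oxide), so both epoxide centres are reagent-controlled and the geometry stays trans.

Step 13
Reactants: 16 threo epoxy alcohol, 5 3,5-bis(benzyloxy)-2-iodophenol
Product: 17 3,5-bis(benzyloxy)-2-iodophenyl ether of (1R,2S,3R)-1-[4-(benzyloxy)phenyl]-2,3-epoxy-3-(Bot)propan-1-ol (erythro ether, trans-epoxide)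
Conditions: PPh3, diisopropyl azodicarboxylate, toluene, 0 °C → rt
Reagents that add atoms: none
Why: Mitsunobu etherification with inversion at the benzylic carbinol gives the erythro ether with the middle C2 configuration; making the C2–O bond after the epoxidation means that no 1,3-diarylallyl aryl ether, which would ionise and scramble, ever appears.

Step 14
Reactants: 17 erythro epoxy aryl ether
Product: 18 (2R,3S)-5,7-bis(benzyloxy)-2-[4-(benzyloxy)phenyl]-4-(Bot)-8-iodochroman-3-ol, 2,3-trans-3,4-trans (2-aryl and 4-Bot cis)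
Conditions: (CF3)2CHOH/CH2Cl2 (1:1), 0 °C → rt
Reagents that add atoms: none
Why: Hexafluoroisopropanol hydrogen-bonds to the epoxide oxygen, and the C4–O bond, benzylic to bottom ring A and assisted by the O1 lone pair of that ring, is attacked from the rear by the free ortho carbon of the iodinated ring A ether, after which loss of a proton restores aromaticity (epoxy–arene Friedel–Crafts cyclisation, the reaction type known for aryl epoxyalkyl ethers giving flavan-3-ols). Middle ring C closes in the 6-endo-tet mode through a chair-like transition state in which the 2-aryl, 3-oxygen and 4-aryl groups are all equatorial. The new stereocentre C4 is set by inversion at the epoxide carbon, that is anti to the C3 oxygen placed by the Shi epoxidation, and since C2 was fixed in step 13 the erythro ether can only give the 2,3-trans-3,4-trans (2,4-cis) isomer, C3 being retained. The step needs 6-endo over 5-exo opening and C-alkylation at one ring A carbon only: benzylic activation of C4 against the inductively deactivated C3 secures the first, and the iodine on the other ortho carbon secures the second. It also needs an SN2-like opening, which the C6 bromine of the bottom unit should secure by twisting the 5- and 7-benzyloxy groups out of conjugation so that no long-lived cation forms; even a cationic closure would put the C3–H bond in the cation plane and be attacked anti to the C3 oxygen, leading to the same isomer.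

Step 15
Reactants: 18 2,3-trans-3,4-trans flavan-3-ol
Product: 19 (2R)-5,7-bis(benzyloxy)-2-[4-(benzyloxy)phenyl]-4-(Bot)-8-iodochroman-3-one (2,4-cis)
Conditions: Dess–Martin periodinane, NaHCO3, CH2Cl2, 0 °C → rt
Reagents that add atoms: none
Why: Buffered Dess–Martin oxidation gives the flavan-3-one under near-neutral conditions, and the 2,4-cis arrangement is the thermodynamically preferred one, so enolisation cannot degrade it.

Step 16
Reactants: 19 flavan-3-one
Product: 20 (2R,3R)-5,7-bis(benzyloxy)-2-[4-(benzyloxy)phenyl]-4-(Bot)-8-iodochroman-3-ol (2-aryl, 3-OH and 4-Bot all cis)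
Conditions: LiBH(sec-Bu)3 (L-Selectride), THF, −78 °C
Reagents that add atoms: none
Why: The bulky hydride attacks the ketone from the face opposite to the two cis aryl groups on C2 and C4, so the hydroxyl ends up cis to both and C3 is inverted (the oxidation–reduction used to turn 2,3-trans into 2,3-cis flavan-3-ols).

Step 17
Reactants: 20 all-cis flavan-3-ol
Product: 21 (2R,3R)-3,5,7-tris(benzyloxy)-2-[4-(benzyloxy)phenyl]-4-(Bot)-8-iodochromane (all-cis)
Conditions: NaH, BnBr, Bu4NI (cat.), DMF, 0 °C → rt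
Reagents that add atoms: benzyl bromide, BrCc1ccccc1
Why: Williamson etherification protects the 3-hydroxyl against the later Mitsunobu and oxidation steps.

Step 18
Reactants: 21 8-iodo dimer
Product: 23 (2R,3R)-3,5,7-tris(benzyloxy)-2-[4-(benzyloxy)phenyl]-4-(Bot)chromane-8-carbaldehyde (all-cis), via arylmagnesium chloride 22 (not isolated)
Conditions: i-PrMgCl·LiCl, THF, −20 → 0 °C; then DMF; aq. NH4Cl
Reagents that add atoms: N,N-dimethylformamide, CN(C)C=O
Why: Iodine–magnesium exchange is much faster for the aryl iodide than for the hindered aryl bromide of the bottom unit, and trapping with DMF gives the aldehyde at middle C8 only, because the iodine came in with the ring A phenol.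

Step 19
Reactants: 23 middle 8-carbaldehyde
Product: 24 (2R,3R)-3,5,7-tris(benzyloxy)-2-[4-(benzyloxy)phenyl]-6-bromo-4-(Bot)chromane-8-carbaldehyde (Dim–CHO)
Conditions: N-bromosuccinimide, CH2Cl2/MeCN, 0 °C, dark
Reagents that add atoms: N-bromosuccinimide, BrN1C(=O)CCC1=O
Why: Electrophilic bromination at middle C6, the only free ring A position left in the molecule (the alkoxyphenyl rings B are far less reactive), gives the middle unit the same blocking and attenuating bromine as the bottom unit.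

**Top unit**

Step 20
Reactants: 24 Dim–CHO, 13 4'-(benzyloxy)acetophenone
Product: 25 (E)-1-[4-(benzyloxy)phenyl]-3-(Dim)prop-2-en-1-one
Conditions: KOH, EtOH/THF, rt
Reagents that add atoms: none
Why: Claisen–Schmidt condensation as in step 10.

Step 21
Reactants: 25 chalcone
Product: 26 (S,E)-1-[4-(benzyloxy)phenyl]-3-(Dim)prop-2-en-1-ol
Conditions: (R)-1-methyl-3,3-diphenyltetrahydro-1H,3H-pyrrolo[1,2-c][1,3,2]oxazaborole ((R)-Me-CBS), BH3·SMe2, THF, −30 °C; MeOH
Reagents that add atoms: none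
Why: CBS reduction as in step 11 with the enantiomeric catalyst sets the carbinol centre as (S), as the mirror-image top unit requires.

Step 22
Reactants: 26 (S)-allylic alcohol
Product: 27 (1R,2S,3S)-1-[4-(benzyloxy)phenyl]-2,3-epoxy-3-(Dim)propan-1-ol (threo alcohol, trans-epoxide)
Conditions: enantiomer of the Shi ketone of step 12 (L-fructose-derived), Oxone (2KHSO5·KHSO4·K2SO4), K2CO3, Bu4NHSO4, MeCN/CH2(OMe)2/aq. Na2B4O7 buffer, 0 °C
Reagents that add atoms: potassium peroxymonosulfate, [K+].[O-]S(=O)(=O)OO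
Why: Shi epoxidation as in step 12; the enantiomeric dioxirane attacks the opposite alkene face and gives the mirror-image trans-epoxide.

Step 23
Reactants: 27 threo epoxy alcohol, 4 3,5-bis(benzyloxy)phenol
Product: 28 3,5-bis(benzyloxy)phenyl ether of (1S,2R,3S)-1-[4-(benzyloxy)phenyl]-2,3-epoxy-3-(Dim)propan-1-ol (erythro ether, trans-epoxide)
Conditions: PPh3, diisopropyl azodicarboxylate, toluene, 0 °C → rt
Reagents that add atoms: none
Why: Mitsunobu etherification with inversion as in step 13; the top ring A needs no handle, so the parent phenol is used.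

Step 24
Reactants: 28 erythro epoxy aryl ether
Product: 29 (2S,3R)-5,7-bis(benzyloxy)-2-[4-(benzyloxy)phenyl]-4-(Dim)chroman-3-ol, 2,3-trans-3,4-trans (2-aryl and 4-Dim cis)
Conditions: (CF3)2CHOH/CH2Cl2 (1:1), 0 °C → rt
Reagents that add atoms: none
Why: The same 6-endo epoxy–arene cyclisation as in step 14 forms top C4–C4a with inversion at the epoxide carbon benzylic to middle ring A; the two ortho carbons of the symmetric top ring A are equivalent, so there is no regiochemical question.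

Step 25
Reactants: 29 trimer flavan-3-ol
Product: 30 (2S)-5,7-bis(benzyloxy)-2-[4-(benzyloxy)phenyl]-4-(Dim)chroman-3-one (2,4-cis)
Conditions: Dess–Martin periodinane, NaHCO3, CH2Cl2, 0 °C → rt
Reagents that add atoms: none
Why: Dess–Martin oxidation as in step 15; the top 3-hydroxyl is the only free alcohol.

Step 26
Reactants: 30 flavan-3-one
Product: 31 (2S,3S)-5,7-bis(benzyloxy)-2-[4-(benzyloxy)phenyl]-4-(Dim)chroman-3-ol (2-aryl, 3-OH and 4-Dim all cis)
Conditions: LiBH(sec-Bu)3 (L-Selectride), THF, −78 °C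
Reagents that add atoms: none
Why: Hydride delivery anti to the two cis aryl groups as in step 16 inverts top C3 and completes the all-cis top unit.

Step 27
Reactants: 31 protected trimer
Product: 32 the target CNP0159291.1: top unit (2S,3S,4R), middle unit (2R,3R,4S), bottom unit (2S,3S,4R)
Conditions: H2 (1 atm), Pd(OH)2/C, Et3N (2.2 equiv), THF/MeOH/H2O, rt
Reagents that add atoms: none
Why: Catalytic hydrogenolysis cleaves the twelve O–benzyl bonds and both aryl C–Br bonds in one operation, triethylamine takes up the hydrogen bromide so that the acid-labile 4-hydroxyflavan unit is not ionised, and the primary O–CH2Ph bonds should cleave faster than the ring C–O bonds at C2 and at bottom C4.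

**Compound list**

1 | 4-(benzyloxy)benzaldehyde | O=Cc1ccc(OCc9ccccc9)cc1 | starting material
2 | rac-1-[4-(benzyloxy)phenyl]prop-2-en-1-ol | C=CC(O)c1ccc(OCc9ccccc9)cc1 | intermediate
3 | (R)-[4-(benzyloxy)phenyl][(S)-oxiran-2-yl]methanol | O[C@H](c1ccc(OCc9ccccc9)cc1)[C@@H]2CO2 | intermediate
4 | 3,5-bis(benzyloxy)phenol | Oc1cc(OCc9ccccc9)cc(OCc9ccccc9)c1 | starting material
5 | 3,5-bis(benzyloxy)-2-iodophenol | Oc1cc(OCc9ccccc9)cc(OCc9ccccc9)c1I | intermediate
6 | (S)-2-{(S)-[4-(benzyloxy)phenyl][3,5-bis(benzyloxy)-2-iodophenoxy]methyl}oxirane | Ic1c(OCc9ccccc9)cc(OCc9ccccc9)cc1O[C@@H](c1ccc(OCc9ccccc9)cc1)[C@@H]2CO2 | intermediate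
7 | (2S,3S)-5,7-bis(benzyloxy)-2-[4-(benzyloxy)phenyl]-8-iodochroman-3-ol | Ic1c(OCc9ccccc9)cc(OCc9ccccc9)c2c1O[C@@H](c1ccc(OCc9ccccc9)cc1)[C@@H](O)C2 | intermediate
8 | (2S,3S,4R)-5,7-bis(benzyloxy)-2-[4-(benzyloxy)phenyl]-8-iodochromane-3,4-diol | Ic1c(OCc9ccccc9)cc(OCc9ccccc9)c2c1O[C@@H](c1ccc(OCc9ccccc9)cc1)[C@@H](O)[C@@H]2O | intermediate
9 | (2S,3S,4R)-3,4,5,7-tetrakis(benzyloxy)-2-[4-(benzyloxy)phenyl]-8-iodochromane | Ic1c(OCc9ccccc9)cc(OCc9ccccc9)c2c1O[C@@H](c1ccc(OCc9ccccc9)cc1)[C@@H](OCc9ccccc9)[C@@H]2OCc9ccccc9 | intermediate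
10 | 8-lithio derivative of 9 (aryllithium) | [Li]c1c(OCc9ccccc9)cc(OCc9ccccc9)c2c1O[C@@H](c1ccc(OCc9ccccc9)cc1)[C@@H](OCc9ccccc9)[C@@H]2OCc9ccccc9 | intermediate
11 | (2S,3S,4R)-3,4,5,7-tetrakis(benzyloxy)-2-[4-(benzyloxy)phenyl]chromane-8-carbaldehyde | O=Cc1c(OCc9ccccc9)cc(OCc9ccccc9)c2c1O[C@@H](c1ccc(OCc9ccccc9)cc1)[C@@H](OCc9ccccc9)[C@@H]2OCc9ccccc9 | intermediate
12 | Bot–CHO, (2S,3S,4R)-3,4,5,7-tetrakis(benzyloxy)-2-[4-(benzyloxy)phenyl]-6-bromochromane-8-carbaldehyde | O=Cc1c(OCc9ccccc9)c(Br)c(OCc9ccccc9)c2c1O[C@@H](c1ccc(OCc9ccccc9)cc1)[C@@H](OCc9ccccc9)[C@@H]2OCc9ccccc9 | intermediate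
13 | 4'-(benzyloxy)acetophenone | CC(=O)c1ccc(OCc9ccccc9)cc1 | starting material
14 | (E)-1-[4-(benzyloxy)phenyl]-3-(Bot)prop-2-en-1-one | O=C(/C=C/c3c(OCc9ccccc9)c(Br)c(OCc9ccccc9)c4c3O[C@@H](c5ccc(OCc9ccccc9)cc5)[C@@H](OCc9ccccc9)[C@@H]4OCc9ccccc9)c1ccc(OCc9ccccc9)cc1 | intermediate
15 | (R,E)-1-[4-(benzyloxy)phenyl]-3-(Bot)prop-2-en-1-ol | O[C@H](/C=C/c3c(OCc9ccccc9)c(Br)c(OCc9ccccc9)c4c3O[C@@H](c5ccc(OCc9ccccc9)cc5)[C@@H](OCc9ccccc9)[C@@H]4OCc9ccccc9)c1ccc(OCc9ccccc9)cc1 | intermediate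
16 | (1S,2R,3R)-1-[4-(benzyloxy)phenyl]-2,3-epoxy-3-(Bot)propan-1-ol | O[C@H]([C@H]2O[C@@H]2c3c(OCc9ccccc9)c(Br)c(OCc9ccccc9)c4c3O[C@@H](c5ccc(OCc9ccccc9)cc5)[C@@H](OCc9ccccc9)[C@@H]4OCc9ccccc9)c1ccc(OCc9ccccc9)cc1 | intermediate
17 | 3,5-bis(benzyloxy)-2-iodophenyl ether of (1R,2S,3R)-1-[4-(benzyloxy)phenyl]-2,3-epoxy-3-(Bot)propan-1-ol (key-step precursor) | Ic1c(OCc9ccccc9)cc(OCc9ccccc9)cc1O[C@@H]([C@H]2O[C@@H]2c3c(OCc9ccccc9)c(Br)c(OCc9ccccc9)c4c3O[C@@H](c5ccc(OCc9ccccc9)cc5)[C@@H](OCc9ccccc9)[C@@H]4OCc9ccccc9)c1ccc(OCc9ccccc9)cc1 | intermediate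
18 | (2R,3S)-5,7-bis(benzyloxy)-2-[4-(benzyloxy)phenyl]-4-(Bot)-8-iodochroman-3-ol, 2,3-trans-3,4-trans (key-step product) | Ic6c(OCc9ccccc9)cc(OCc9ccccc9)c7c6O[C@H](c8ccc(OCc9ccccc9)cc8)[C@@H](O)[C@@H]7c3c(OCc9ccccc9)c(Br)c(OCc9ccccc9)c4c3O[C@@H](c5ccc(OCc9ccccc9)cc5)[C@@H](OCc9ccccc9)[C@@H]4OCc9ccccc9 | intermediate
19 | (2R)-5,7-bis(benzyloxy)-2-[4-(benzyloxy)phenyl]-4-(Bot)-8-iodochroman-3-one, 2,4-cis | Ic6c(OCc9ccccc9)cc(OCc9ccccc9)c7c6O[C@H](c8ccc(OCc9ccccc9)cc8)C(=O)[C@@H]7c3c(OCc9ccccc9)c(Br)c(OCc9ccccc9)c4c3O[C@@H](c5ccc(OCc9ccccc9)cc5)[C@@H](OCc9ccccc9)[C@@H]4OCc9ccccc9 | intermediate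
20 | (2R,3R)-5,7-bis(benzyloxy)-2-[4-(benzyloxy)phenyl]-4-(Bot)-8-iodochroman-3-ol, all-cis | Ic6c(OCc9ccccc9)cc(OCc9ccccc9)c7c6O[C@H](c8ccc(OCc9ccccc9)cc8)[C@H](O)[C@@H]7c3c(OCc9ccccc9)c(Br)c(OCc9ccccc9)c4c3O[C@@H](c5ccc(OCc9ccccc9)cc5)[C@@H](OCc9ccccc9)[C@@H]4OCc9ccccc9 | intermediate
21 | (2R,3R)-3,5,7-tris(benzyloxy)-2-[4-(benzyloxy)phenyl]-4-(Bot)-8-iodochromane, all-cis | Ic6c(OCc9ccccc9)cc(OCc9ccccc9)c7c6O[C@H](c8ccc(OCc9ccccc9)cc8)[C@H](OCc9ccccc9)[C@@H]7c3c(OCc9ccccc9)c(Br)c(OCc9ccccc9)c4c3O[C@@H](c5ccc(OCc9ccccc9)cc5)[C@@H](OCc9ccccc9)[C@@H]4OCc9ccccc9 | intermediate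
22 | 8-chloromagnesio derivative of 21 (arylmagnesium chloride) | Cl[Mg]c6c(OCc9ccccc9)cc(OCc9ccccc9)c7c6O[C@H](c8ccc(OCc9ccccc9)cc8)[C@H](OCc9ccccc9)[C@@H]7c3c(OCc9ccccc9)c(Br)c(OCc9ccccc9)c4c3O[C@@H](c5ccc(OCc9ccccc9)cc5)[C@@H](OCc9ccccc9)[C@@H]4OCc9ccccc9 | intermediate
23 | (2R,3R)-3,5,7-tris(benzyloxy)-2-[4-(benzyloxy)phenyl]-4-(Bot)chromane-8-carbaldehyde, all-cis | O=Cc6c(OCc9ccccc9)cc(OCc9ccccc9)c7c6O[C@H](c8ccc(OCc9ccccc9)cc8)[C@H](OCc9ccccc9)[C@@H]7c3c(OCc9ccccc9)c(Br)c(OCc9ccccc9)c4c3O[C@@H](c5ccc(OCc9ccccc9)cc5)[C@@H](OCc9ccccc9)[C@@H]4OCc9ccccc9 | intermediate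
24 | Dim–CHO, the 6-bromo derivative of 23 | O=Cc6c(OCc9ccccc9)c(Br)c(OCc9ccccc9)c7c6O[C@H](c8ccc(OCc9ccccc9)cc8)[C@H](OCc9ccccc9)[C@@H]7c3c(OCc9ccccc9)c(Br)c(OCc9ccccc9)c4c3O[C@@H](c5ccc(OCc9ccccc9)cc5)[C@@H](OCc9ccccc9)[C@@H]4OCc9ccccc9 | intermediate
25 | (E)-1-[4-(benzyloxy)phenyl]-3-(Dim)prop-2-en-1-one | O=C(/C=C/c6c(OCc9ccccc9)c(Br)c(OCc9ccccc9)c7c6O[C@H](c8ccc(OCc9ccccc9)cc8)[C@H](OCc9ccccc9)[C@@H]7c3c(OCc9ccccc9)c(Br)c(OCc9ccccc9)c4c3O[C@@H](c5ccc(OCc9ccccc9)cc5)[C@@H](OCc9ccccc9)[C@@H]4OCc9ccccc9)c1ccc(OCc9ccccc9)cc1 | intermediate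
26 | (S,E)-1-[4-(benzyloxy)phenyl]-3-(Dim)prop-2-en-1-ol | O[C@@H](/C=C/c6c(OCc9ccccc9)c(Br)c(OCc9ccccc9)c7c6O[C@H](c8ccc(OCc9ccccc9)cc8)[C@H](OCc9ccccc9)[C@@H]7c3c(OCc9ccccc9)c(Br)c(OCc9ccccc9)c4c3O[C@@H](c5ccc(OCc9ccccc9)cc5)[C@@H](OCc9ccccc9)[C@@H]4OCc9ccccc9)c1ccc(OCc9ccccc9)cc1 | intermediate
27 | (1R,2S,3S)-1-[4-(benzyloxy)phenyl]-2,3-epoxy-3-(Dim)propan-1-ol | O[C@@H]([C@@H]2O[C@H]2c6c(OCc9ccccc9)c(Br)c(OCc9ccccc9)c7c6O[C@H](c8ccc(OCc9ccccc9)cc8)[C@H](OCc9ccccc9)[C@@H]7c3c(OCc9ccccc9)c(Br)c(OCc9ccccc9)c4c3O[C@@H](c5ccc(OCc9ccccc9)cc5)[C@@H](OCc9ccccc9)[C@@H]4OCc9ccccc9)c1ccc(OCc9ccccc9)cc1 | intermediate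
28 | 3,5-bis(benzyloxy)phenyl ether of (1S,2R,3S)-1-[4-(benzyloxy)phenyl]-2,3-epoxy-3-(Dim)propan-1-ol | c1c(OCc9ccccc9)cc(OCc9ccccc9)cc1O[C@H]([C@@H]2O[C@H]2c6c(OCc9ccccc9)c(Br)c(OCc9ccccc9)c7c6O[C@H](c8ccc(OCc9ccccc9)cc8)[C@H](OCc9ccccc9)[C@@H]7c3c(OCc9ccccc9)c(Br)c(OCc9ccccc9)c4c3O[C@@H](c5ccc(OCc9ccccc9)cc5)[C@@H](OCc9ccccc9)[C@@H]4OCc9ccccc9)c1ccc(OCc9ccccc9)cc1 | intermediate
29 | (2S,3R)-5,7-bis(benzyloxy)-2-[4-(benzyloxy)phenyl]-4-(Dim)chroman-3-ol, 2,3-trans-3,4-trans | c1c(OCc9ccccc9)cc(OCc9ccccc9)c2c1O[C@@H](c1ccc(OCc9ccccc9)cc1)[C@H](O)[C@H]2c6c(OCc9ccccc9)c(Br)c(OCc9ccccc9)c7c6O[C@H](c8ccc(OCc9ccccc9)cc8)[C@H](OCc9ccccc9)[C@@H]7c3c(OCc9ccccc9)c(Br)c(OCc9ccccc9)c4c3O[C@@H](c5ccc(OCc9ccccc9)cc5)[C@@H](OCc9ccccc9)[C@@H]4OCc9ccccc9 | intermediate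
30 | (2S)-5,7-bis(benzyloxy)-2-[4-(benzyloxy)phenyl]-4-(Dim)chroman-3-one, 2,4-cis | c1c(OCc9ccccc9)cc(OCc9ccccc9)c2c1O[C@@H](c1ccc(OCc9ccccc9)cc1)C(=O)[C@H]2c6c(OCc9ccccc9)c(Br)c(OCc9ccccc9)c7c6O[C@H](c8ccc(OCc9ccccc9)cc8)[C@H](OCc9ccccc9)[C@@H]7c3c(OCc9ccccc9)c(Br)c(OCc9ccccc9)c4c3O[C@@H](c5ccc(OCc9ccccc9)cc5)[C@@H](OCc9ccccc9)[C@@H]4OCc9ccccc9 | intermediate
31 | (2S,3S)-5,7-bis(benzyloxy)-2-[4-(benzyloxy)phenyl]-4-(Dim)chroman-3-ol, all-cis (protected trimer) | c1c(OCc9ccccc9)cc(OCc9ccccc9)c2c1O[C@@H](c1ccc(OCc9ccccc9)cc1)[C@@H](O)[C@H]2c6c(OCc9ccccc9)c(Br)c(OCc9ccccc9)c7c6O[C@H](c8ccc(OCc9ccccc9)cc8)[C@H](OCc9ccccc9)[C@@H]7c3c(OCc9ccccc9)c(Br)c(OCc9ccccc9)c4c3O[C@@H](c5ccc(OCc9ccccc9)cc5)[C@@H](OCc9ccccc9)[C@@H]4OCc9ccccc9 | intermediate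
32 | CNP0159291.1, trimer of a top (2S,3S,4R)-flavan-3-ol, a middle (2R,3R,4S)-flavan-3-ol and a bottom (2S,3S,4R)-flavan-3,4-diol linked top C4–middle C8 and middle C4–bottom C8 | Oc1ccc([C@H]2Oc3c(c(O)cc(O)c3[C@H]3c4c(O)cc(O)cc4O[C@@H](c4ccc(O)cc4)[C@H]3O)[C@@H](c3c(O)cc(O)c4c3O[C@@H](c3ccc(O)cc3)[C@@H](O)[C@@H]4O)[C@H]2O)cc1 | target

**Step count and risks**

Total: 27 steps. Longest linear sequence: 26 steps (steps 1, 2 and 4–27; step 3 is a one-step side branch).

The three steps most likely to fail: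

1. Step 14 (the same applies to its repeat, step 24). What may go wrong: the epoxide ionises to a benzylic cation faster than ring A attacks, so that a 1,2-hydride shift to the ketone or attack syn to the C3 oxygen competes and the stereochemical relay to C4 is eroded. Fallback: the two ring bonds are made in the opposite order, setting out from epoxy alcohol 16 and returning at 18.
   - Phenol 5 is C-alkylated in hexafluoroisopropanol at its free position beside the hydroxyl by the benzylic epoxide carbon of 16 (intermolecular Friedel–Crafts opening with inversion), giving the diol-phenol F1.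
   - F1 is heated with HC(OEt)3 and pyridinium p-toluenesulfonate; the cyclic orthoformate of the 1,2-diol is opened at benzylic C2 by the phenol oxygen with inversion, which closes ring C through O1–C2 and gives the 3-O-formate F2.
   - K2CO3 in methanol cleaves the formate of F2 and gives 18.
   - This detour also avoids the intermolecular etherification of step 13.

2. Step 11 (and step 21). What may go wrong: poor facial discrimination, since the oxazaborolidine has to tell an aryl flank from an alkenyl flank, with uncatalysed borane reduction lowering the selectivity further. Fallback: the carbinol centre is set by addition to an aldehyde instead of by ketone reduction, setting out from aldehyde 12 and returning at 15.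
   - 12 is homologated with dimethyl (1-diazo-2-oxopropyl)phosphonate and K2CO3 in methanol (Ohira–Bestmann) to the 8-ethynyl compound F3.
   - Hydroboration of F3 with dicyclohexylborane gives the (E)-alkenylborane F4.
   - Transmetallation with Me2Zn gives the alkenylzinc F5.
   - F5 adds to aldehyde 1 in the presence of the enantiomer of 3-exo-morpholinoisoborneol that delivers the (R)-carbinol, giving 15 with the alkene geometry fixed by the syn hydroboration.

3. Step 27. What may go wrong: hydrogen bromide released during C–Br hydrogenolysis, or over-reduction at the benzylic C4–O bond of the bottom unit, destroys the 4-hydroxyflavan unit through ionisation at C4 once the phenols are free. Fallback: the two tasks are separated, setting out from 31 and returning at 32.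
   - Both bromines are removed first by radical reduction (Bu3SnH, azobisisobutyronitrile, toluene, 80 °C) to give the bromine-free dodecabenzyl ether F6.
   - F6 is hydrogenolysed under neutral, amine-free conditions (H2, Pd(OH)2/C, THF/MeOH, stopped at full debenzylation), so that no acid is formed beside the free target 32.

Further compounds
F1 | step 14 | 1-[4-(benzyloxy)phenyl]-3-(Bot)-3-[4,6-bis(benzyloxy)-2-hydroxy-3-iodophenyl]propane-1,2-diol (threo 1,2-diol, C3 configured as C4 of 18) | O[C@H]([C@@H](O)[C@H](c3c(OCc9ccccc9)c(Br)c(OCc9ccccc9)c4c3O[C@@H](c5ccc(OCc9ccccc9)cc5)[C@@H](OCc9ccccc9)[C@@H]4OCc9ccccc9)c6c(O)c(I)c(OCc9ccccc9)cc6OCc9ccccc9)c1ccc(OCc9ccccc9)cc1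
F2 | step 14 | 3-O-formate of 18 | Ic6c(OCc9ccccc9)cc(OCc9ccccc9)c7c6O[C@H](c8ccc(OCc9ccccc9)cc8)[C@@H](OC=O)[C@@H]7c3c(OCc9ccccc9)c(Br)c(OCc9ccccc9)c4c3O[C@@H](c5ccc(OCc9ccccc9)cc5)[C@@H](OCc9ccccc9)[C@@H]4OCc9ccccc9
F3 | step 11 | Bot–C≡CH, (2S,3S,4R)-3,4,5,7-tetrakis(benzyloxy)-2-[4-(benzyloxy)phenyl]-6-bromo-8-ethynylchromane | C#Cc3c(OCc9ccccc9)c(Br)c(OCc9ccccc9)c4c3O[C@@H](c5ccc(OCc9ccccc9)cc5)[C@@H](OCc9ccccc9)[C@@H]4OCc9ccccc9
F4 | step 11 | dicyclohexyl[(E)-2-(Bot)ethenyl]borane | C1CCCCC1B(C1CCCCC1)/C=C/c3c(OCc9ccccc9)c(Br)c(OCc9ccccc9)c4c3O[C@@H](c5ccc(OCc9ccccc9)cc5)[C@@H](OCc9ccccc9)[C@@H]4OCc9ccccc9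
F5 | step 11 | methyl[(E)-2-(Bot)ethenyl]zinc | C[Zn]/C=C/c3c(OCc9ccccc9)c(Br)c(OCc9ccccc9)c4c3O[C@@H](c5ccc(OCc9ccccc9)cc5)[C@@H](OCc9ccccc9)[C@@H]4OCc9ccccc9
F6 | step 27 | bromine-free analogue of 31 (dodecabenzyl ether of the target) | c1c(OCc9ccccc9)cc(OCc9ccccc9)c2c1O[C@@H](c1ccc(OCc9ccccc9)cc1)[C@@H](O)[C@H]2c6c(OCc9ccccc9)cc(OCc9ccccc9)c7c6O[C@H](c8ccc(OCc9ccccc9)cc8)[C@H](OCc9ccccc9)[C@@H]7c3c(OCc9ccccc9)cc(OCc9ccccc9)c4c3O[C@@H](c5ccc(OCc9ccccc9)cc5)[C@@H](OCc9ccccc9)[C@@H]4OCc9ccccc9
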